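**Plan**
Retrosynthesis (azulene numbering: C3 carbinol, C3a–C8a ring fusion, C4 ester carbon, C7 ketone): cut the aryl silyl ether and the C4–O ester bond, take the C7 carbonyl back to CH2 (allylic oxidation) and C4–OH back to a ketone.
The C3a–C8a bond joins a tertiary CH to the methyl-bearing quaternary carbon and lies between the C4 oxygen and the C3 carbinol. This O–C4–C3a(H)–C3–O array around a ring-fusion bond is the retron of a pinacol-type 1,2-shift, so the bond is cut and C8a is rejoined to C4.
This gives an all-cis 1,2,8a-triol 1-mesylate of a cis-decalin: the cyclopentane arises by contraction of one six-membered ring and the cycloheptanone by one-carbon expansion of the other.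
Forward: Robinson annulation of 2,5-dimethylcyclohexanone with methyl vinyl ketone, isopropyl addition, directed dihydroxylation, mesylation, 1,2-shift (5/7 core), enone formation, directed reduction, esterification, allylic oxidation, desilylation.
Stereochemistry: the quaternary carbon comes from a chiral-imine Michael addition, the carbinol from attack anti to the angular methyl, the cis-diol from hydroxyl-directed osmylation, C3a (trans fusion) from inversion in the antiperiplanar shift, and C4 from hydroxyl-directed hydride delivery.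

Key step: step 6

Remark: 1 is used as the commercial stereoisomer mixture; its untouched methyl centre (C7 of the naphthalenes, C6 of the azulenes) stays a mixture of epimers, is left open in the SMILES and becomes sp2 in step 7.
Remark: the amine antipode in step 1 is assigned by analogy with 2-methylcyclohexanone (where the enantiomeric amine gives the (R)-diketone) and would be exchanged if the sense of induction were reversed.

Step 1
Reactants: 1 2,5-dimethylcyclohexan-1-one; 2 (R)-1-phenylethan-1-amine; 3 but-3-en-2-one (methyl vinyl ketone)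
Product: 6 (2S)-2,5-dimethyl-2-(3-oxobutyl)cyclohexan-1-one, via ketimine 4 (not isolated), via Michael-adduct imine 5 (not isolated)
Conditions: 2 (1.0 equiv), TsOH (cat.), PhMe, reflux, –H2O; then 3, THF, 40 °C; then 20% aq AcOH, rt
Reagents that add atoms: water, O
Why: Chiral-imine Michael addition, in which the more substituted secondary-enamine tautomer of 4 should add to the enone through a compact aza-ene-like transition state on the face away from the phenyl group of the auxiliary, setting the quaternary carbon as (S) before hydrolysis returns the amine.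

Step 2
Reactants: 6 (2S)-2,5-dimethyl-2-(3-oxobutyl)cyclohexan-1-one
Product: 7 (4aS)-4a,7-dimethyl-4,4a,5,6,7,8-hexahydronaphthalen-2(3H)-one
Conditions: NaOMe, MeOH, 60 °C
Reagents that add atoms: none
Why: Second stage of the Robinson annulation, in which the methyl ketone enolate should add to the ring ketone (six-membered ring) and dehydrate to the conjugated octalone without touching the quaternary centre.

Step 3
Reactants: 7 (4aS)-4a,7-dimethyl-4,4a,5,6,7,8-hexahydronaphthalen-2(3H)-one
Product: 8 (2R,4aS)-4a,7-dimethyl-2-(propan-2-yl)-2,3,4,4a,5,6,7,8-octahydronaphthalen-2-ol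
Conditions: iPrMgCl, CeCl3, THF, –78 → 0 °C; aq NH4Cl
Reagents that add atoms: isopropylmagnesium chloride, CC(C)[Mg]Cl
Why: Organocerium 1,2-addition to the enone, which should take the pseudo-axial trajectory on the face opposite the angular methyl (as in hydride and alkyl additions to angularly methylated octalones), so that the new tertiary hydroxyl is cis to that methyl.

Step 4
Reactants: 8 (2R,4aS)-4a,7-dimethyl-2-(propan-2-yl)-2,3,4,4a,5,6,7,8-octahydronaphthalen-2-ol
Product: 10 (1S,2R,4aS,8aR)-4a,7-dimethyl-2-(propan-2-yl)decahydronaphthalene-1,2,8a-triol, via osmate ester TMEDA complex 9 (not isolated)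
Conditions: OsO4 (1.05 equiv), TMEDA, CH2Cl2, –78 °C; then aq Na2SO3, THF, 60 °C
Reagents that add atoms: osmium tetroxide, O=[Os](=O)(=O)=O
Why: Hydrogen-bond-directed dihydroxylation, in which the OsO4–diamine complex should be delivered by the allylic tertiary hydroxyl to its own face of the trisubstituted alkene, giving the all-cis triol with a cis ring fusion (both new C–O bonds cis to the angular methyl).

Step 5
Reactants: 10 (1S,2R,4aS,8aR)-4a,7-dimethyl-2-(propan-2-yl)decahydronaphthalene-1,2,8a-triol
Product: 11 (1S,2R,4aS,8aR)-2,8a-dihydroxy-4a,7-dimethyl-2-(propan-2-yl)decahydronaphthalen-1-yl methanesulfonate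
Conditions: MsCl, Et3N, CH2Cl2, –20 → 0 °C
Reagents that add atoms: methanesulfonyl chloride, CS(=O)(=O)Cl
Why: Sulfonylation via sulfene should take only the secondary (equatorial) hydroxyl, the two tertiary hydroxyls being inert under these conditions, and no stereocentre is touched.

Step 6
Reactants: 11 (1S,2R,4aS,8aR)-2,8a-dihydroxy-4a,7-dimethyl-2-(propan-2-yl)decahydronaphthalen-1-yl methanesulfonate
Product: 12 (3R,3aR,8aS)-3-hydroxy-6,8a-dimethyl-3-(propan-2-yl)octahydroazulen-4(1H)-one
Conditions: Et3Al (3 equiv), CH2Cl2, –78 → 0 °C; aq KNaC4H4O6 (tartrate)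
Reagents that add atoms: none
Why: Et3Al turns both tertiary hydroxyls into aluminium alkoxides and activates the equatorial C1 mesylate; as the C1–O bond lengthens, the antiperiplanar C8a–C4a ring-fusion bond shifts from C8a to C1 and the C8a alkoxide collapses to the C4 ketone of the azulene (pinacol-type, i.e. semipinacol, 1,2-shift). The closest known reaction type is the pinacol-type rearrangement of vicinal diol monosulfonates, including its organoaluminium-promoted form and the conversion of hydronaphthalene diol monosulfonates into hydroazulenones. The cyclopentane closes by the 1,2-alkyl shift itself (formally a 3-exo-tet displacement at C1, six-to-five ring contraction), and the same bond movement expands the second six-membered ring to the cycloheptanone, so no separate cyclization is involved. The new CH centre (C3a) is set by inversion at C1 and the migrating quaternary carbon keeps its configuration; in the reacting chair (mesylate and isopropyl equatorial, both tertiary hydroxyls axial) this carbon carries its methyl equatorial and the ring A methylene axial, so the acyl carbon and that methylene end up trans and the ring fusion is trans, while C3 is untouched. The step needs migration of the ring-fusion bond and not of the C8a–C8 bond (gauche to the leaving group, so not aligned) or of the C2–C3 bond (aligned, but a CH2 migrating carbon pushed by the C2 alkoxide); the higher migratory aptitude of the fully substituted C4a should secure it. The resulting aluminium aldolate should resist retro-aldol cleavage until the tartrate work-up.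

Step 7
Reactants: 12 (3R,3aR,8aS)-3-hydroxy-6,8a-dimethyl-3-(propan-2-yl)octahydroazulen-4(1H)-one
Product: 15 (3R,3aR,8aS)-3-hydroxy-6,8a-dimethyl-3-(propan-2-yl)-2,3,3a,7,8,8a-hexahydroazulen-4(1H)-one, via bis-silyl enol ether 13 (not isolated), via silyl ether enone 14 (not isolated)
Conditions: TMSOTf, Et3N, CH2Cl2, 0 °C; then Pd(OAc)2 (1.1 equiv), MeCN, rt; then 1 M HCl, THF, 0 °C
Reagents that add atoms: none
Why: Saegusa–Ito oxidation, in which the less hindered silyl enol ether (towards C5) should undergo palladation and β-hydride loss from C6 to give the trisubstituted enone from both C6 epimers (an enol ether towards C3a has no β-hydrogen and simply reverts), while the tertiary hydroxyl is masked as its silyl ether until the acid work-up.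

Step 8
Reactants: 15 (3R,3aR,8aS)-3-hydroxy-6,8a-dimethyl-3-(propan-2-yl)-2,3,3a,7,8,8a-hexahydroazulen-4(1H)-one
Product: 16 (3R,3aS,4S,8aS)-6,8a-dimethyl-3-(propan-2-yl)-1,2,3,3a,4,7,8,8a-octahydroazulene-3,4-diol
Conditions: Me4NBH(OAc)3, MeCN/AcOH, –30 °C
Reagents that add atoms: none
Why: Evans–Saksena hydroxyl-directed 1,2-reduction, in which the alkoxyborohydride formed on the C3 hydroxyl should deliver hydride through a six-membered transition state to the only carbonyl face it can reach, placing the C4 hydroxyl anti to the C3 oxygen (cis to the C3a hydrogen).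

Step 9
Reactants: 17 (E)-3-(4-hydroxyphenyl)prop-2-enoic acid (p-coumaric acid)
Product: 19 (E)-3-[4-(tert-butyldimethylsilyloxy)phenyl]prop-2-enoic acid, via silyl ester 18 (not isolated)
Conditions: TBSCl (2.2 equiv), imidazole, DMF, rt; then K2CO3 (cat.), MeOH, 0 °C
Reagents that add atoms: tert-butyldimethylsilyl chloride, CC(C)(C)[Si](C)(C)Cl
Why: Silylation of phenol and acid followed by selective methanolysis of the far more labile silyl ester should leave the aryl silyl ether and the E alkene intact.

Step 10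
Reactants: 16 (3R,3aS,4S,8aS)-6,8a-dimethyl-3-(propan-2-yl)-1,2,3,3a,4,7,8,8a-octahydroazulene-3,4-diol; 19 (E)-3-[4-(tert-butyldimethylsilyloxy)phenyl]prop-2-enoic acid
Product: 21 (3R,3aS,4S,8aS)-3-hydroxy-6,8a-dimethyl-3-(propan-2-yl)-1,2,3,3a,4,7,8,8a-octahydroazulen-4-yl (2E)-3-[4-(tert-butyldimethylsilyloxy)phenyl]prop-2-enoate, via mixed anhydride 20 (not isolated)
Conditions: 2,4,6-Cl3C6H2COCl, Et3N, THF, rt; then 16, DMAP, PhMe, rt
Reagents that add atoms: none
Why: Yamaguchi esterification, which should acylate only the secondary allylic hydroxyl (the tertiary carbinol is inert) and leaves all stereocentres untouched.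

Step 11
Reactants: 21 (3R,3aS,4S,8aS)-3-hydroxy-6,8a-dimethyl-3-(propan-2-yl)-1,2,3,3a,4,7,8,8a-octahydroazulen-4-yl (2E)-3-[4-(tert-butyldimethylsilyloxy)phenyl]prop-2-enoate
Product: 22 (3R,3aS,4S,8aR)-3-hydroxy-6,8a-dimethyl-7-oxo-3-(propan-2-yl)-1,2,3,3a,4,7,8,8a-octahydroazulen-4-yl (2E)-3-[4-(tert-butyldimethylsilyloxy)phenyl]prop-2-enoate
Conditions: Rh2(C6H10NO)4 (dirhodium tetrakis(caprolactamate), 1 mol %), t-BuOOH (in decane), NaHCO3, CH2Cl2, rt
Reagents that add atoms: tert-butyl hydroperoxide, CC(C)(C)OO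
Why: Dirhodium-catalysed allylic oxidation by tert-butylperoxyl radicals, which should attack the ring methylene C7 next to the methyl-bearing alkene carbon (the only secondary allylic C–H that is not deactivated by an acyloxy group) and give the enone.

Step 12
Reactants: 22 (3R,3aS,4S,8aR)-3-hydroxy-6,8a-dimethyl-7-oxo-3-(propan-2-yl)-1,2,3,3a,4,7,8,8a-octahydroazulen-4-yl (2E)-3-[4-(tert-butyldimethylsilyloxy)phenyl]prop-2-enoate
Product: 23 (3R,3aS,4S,8aR)-3-hydroxy-6,8a-dimethyl-7-oxo-3-(propan-2-yl)-1,2,3,3a,4,7,8,8a-octahydroazulen-4-yl (2E)-3-(4-hydroxyphenyl)prop-2-enoate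
Conditions: Bu4NF, AcOH, THF, 0 °C
Reagents that add atoms: none
Why: Fluoride-mediated cleavage of the aryl silyl ether, buffered with acetic acid so that the γ-acyloxy enone and the ester should survive.

**Compound list**
1 | 2,5-dimethylcyclohexan-1-one (stereoisomer mixture) | CC1CC(=O)C(C)CC1 | starting material
2 | (R)-1-phenylethan-1-amine | C[C@@H](N)c1ccccc1 | starting material
3 | but-3-en-2-one (methyl vinyl ketone) | CC(=O)C=C | starting material
4 | 2,5-dimethyl-N-[(1R)-1-phenylethyl]cyclohexan-1-imine | CC1CC(=N[C@H](C)c2ccccc2)C(C)CC1 | intermediate (not isolated)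
5 | 4-[(1S)-1,4-dimethyl-2-{[(1R)-1-phenylethyl]imino}cyclohexyl]butan-2-one | CC1CC(=N[C@H](C)c2ccccc2)[C@](C)(CCC(C)=O)CC1 | intermediate (not isolated)
6 | (2S)-2,5-dimethyl-2-(3-oxobutyl)cyclohexan-1-one | CC1CC(=O)[C@](C)(CCC(C)=O)CC1 | intermediate
7 | (4aS)-4a,7-dimethyl-4,4a,5,6,7,8-hexahydronaphthalen-2(3H)-one | CC1CC2=CC(=O)CC[C@]2(C)CC1 | intermediate
8 | (2R,4aS)-4a,7-dimethyl-2-(propan-2-yl)-2,3,4,4a,5,6,7,8-octahydronaphthalen-2-ol | CC1CC2=C[C@](O)(C(C)C)CC[C@]2(C)CC1 | intermediate
9 | cyclic osmate ester (hexavalent osmium) of triol 10 at O1 and O8a, TMEDA complex | CC1C[C@]2(O[Os](=O)(=O)O3)[C@@H]3[C@](O)(C(C)C)CC[C@]2(C)CC1.CN(C)CCN(C)C | intermediate (not isolated)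
10 | (1S,2R,4aS,8aR)-4a,7-dimethyl-2-(propan-2-yl)decahydronaphthalene-1,2,8a-triol (all three hydroxyls cis to the angular methyl, cis ring fusion) | CC1C[C@]2(O)[C@@H](O)[C@](O)(C(C)C)CC[C@]2(C)CC1 | intermediate
11 | (1S,2R,4aS,8aR)-2,8a-dihydroxy-4a,7-dimethyl-2-(propan-2-yl)decahydronaphthalen-1-yl methanesulfonate | CC1C[C@]2(O)[C@@H](OS(C)(=O)=O)[C@](O)(C(C)C)CC[C@]2(C)CC1 | intermediate
12 | (3R,3aR,8aS)-3-hydroxy-6,8a-dimethyl-3-(propan-2-yl)octahydroazulen-4(1H)-one (trans ring fusion, hydroxyl cis to the angular methyl) | CC1CC(=O)[C@@H]2[C@](C)(CC[C@@]2(O)C(C)C)CC1 | intermediate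
13 | bis(trimethylsilyl) derivative of 12 (C4 silyl enol ether with C4=C5, C3 silyl ether) | CC1C=C(O[Si](C)(C)C)[C@@H]2[C@](C)(CC[C@@]2(O[Si](C)(C)C)C(C)C)CC1 | intermediate (not isolated)
14 | (3R,3aR,8aS)-6,8a-dimethyl-3-(propan-2-yl)-3-(trimethylsilyloxy)-2,3,3a,7,8,8a-hexahydroazulen-4(1H)-one | CC1=CC(=O)[C@@H]2[C@](C)(CC[C@@]2(O[Si](C)(C)C)C(C)C)CC1 | intermediate (not isolated)
15 | (3R,3aR,8aS)-3-hydroxy-6,8a-dimethyl-3-(propan-2-yl)-2,3,3a,7,8,8a-hexahydroazulen-4(1H)-one | CC1=CC(=O)[C@@H]2[C@](C)(CC[C@@]2(O)C(C)C)CC1 | intermediate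
16 | (3R,3aS,4S,8aS)-6,8a-dimethyl-3-(propan-2-yl)-1,2,3,3a,4,7,8,8a-octahydroazulene-3,4-diol | CC1=C[C@H](O)[C@@H]2[C@](C)(CC[C@@]2(O)C(C)C)CC1 | intermediate
17 | (E)-3-(4-hydroxyphenyl)prop-2-enoic acid | OC(=O)/C=C/c1ccc(O)cc1 | starting material
18 | tert-butyldimethylsilyl (E)-3-[4-(tert-butyldimethylsilyloxy)phenyl]prop-2-enoate | CC(C)(C)[Si](C)(C)OC(=O)/C=C/c1ccc(O[Si](C)(C)C(C)(C)C)cc1 | intermediate (not isolated)
19 | (E)-3-[4-(tert-butyldimethylsilyloxy)phenyl]prop-2-enoic acid | OC(=O)/C=C/c1ccc(O[Si](C)(C)C(C)(C)C)cc1 | intermediate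
20 | (E)-3-[4-(tert-butyldimethylsilyloxy)phenyl]prop-2-enoic 2,4,6-trichlorobenzoic anhydride | O=C(OC(=O)/C=C/c1ccc(O[Si](C)(C)C(C)(C)C)cc1)c1c(Cl)cc(Cl)cc1Cl | intermediate (not isolated)
21 | (3R,3aS,4S,8aS)-3-hydroxy-6,8a-dimethyl-3-(propan-2-yl)-1,2,3,3a,4,7,8,8a-octahydroazulen-4-yl (2E)-3-[4-(tert-butyldimethylsilyloxy)phenyl]prop-2-enoate | CC1=C[C@H](OC(=O)/C=C/c2ccc(O[Si](C)(C)C(C)(C)C)cc2)[C@@H]2[C@](C)(CC[C@@]2(O)C(C)C)CC1 | intermediate
22 | (3R,3aS,4S,8aR)-3-hydroxy-6,8a-dimethyl-7-oxo-3-(propan-2-yl)-1,2,3,3a,4,7,8,8a-octahydroazulen-4-yl (2E)-3-[4-(tert-butyldimethylsilyloxy)phenyl]prop-2-enoate | CC1=C[C@H](OC(=O)/C=C/c2ccc(O[Si](C)(C)C(C)(C)C)cc2)[C@@H]2[C@](C)(CC[C@@]2(O)C(C)C)CC1=O | intermediate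
23 | (3R,3aS,4S,8aR)-3-hydroxy-6,8a-dimethyl-7-oxo-3-(propan-2-yl)-1,2,3,3a,4,7,8,8a-octahydroazulen-4-yl (2E)-3-(4-hydroxyphenyl)prop-2-enoate | CC1=C[C@H](OC(=O)/C=C/c2ccc(O)cc2)[C@@H]2[C@](C)(CC[C@@]2(O)C(C)C)CC1=O | target

**Step count**
Total: 12 steps. Longest linear sequence: 11 steps (steps 1–8 and 10–12); step 9 is a one-step branch.

**Steps most likely to fail, with fallbacks**

Step 6. The risk is ionization of the mesylate with assistance from the C2 alkoxide, so that the C2–C3 bond shifts and the ring contracts in the wrong direction; the β-alkoxy ketone could also open by retro-aldol cleavage once formed. The fallback sets out from 11. Silylation of the less congested C2 hydroxyl (TESOTf, 2,6-lutidine, CH2Cl2, –78 °C) should give (1R,2R,4aS,8aR)-8a-hydroxy-4a,7-dimethyl-2-(propan-2-yl)-2-(triethylsilyloxy)decahydronaphthalen-1-yl methanesulfonate F1. With only the ring-fusion hydroxyl free, KOtBu in t-BuOH/THF should trigger the same 1,2-shift as an alkoxide-driven pinacol-type rearrangement and give (3R,3aR,8aS)-6,8a-dimethyl-3-(propan-2-yl)-3-(triethylsilyloxy)octahydroazulen-4(1H)-one F2, in which neither the competing assistance nor retro-aldol cleavage is possible. HF·pyridine in THF then returns to 12.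

Step 4. The risk is osmylation on the face away from the angular methyl group if steric approach control overrides hydrogen-bond delivery, which would give the trans-fused triol. The fallback sets out from 8 and uses a Woodward cis-hydroxylation (I2, AgOAc, AcOH/H2O, rt). The iodonium ion should form on the open face, and acetate opening followed by acetoxonium formation should place both oxygens on the hindered face, cis to the angular methyl, giving (1S,2R,4aS,8aR)-2,8a-dihydroxy-4a,7-dimethyl-2-(propan-2-yl)decahydronaphthalen-1-yl acetate F3. K2CO3 in MeOH then returns to 10.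

Step 3. The risk is poor facial selectivity together with enolization or hydride transfer by the branched Grignard reagent. The fallback sets out from 7. A slender sp nucleophile with a strong preference for the pseudo-axial trajectory (HC≡CMgBr, CeCl3, THF, –78 °C) should give (2S,4aS)-2-ethynyl-4a,7-dimethyl-2,3,4,4a,5,6,7,8-octahydronaphthalen-2-ol F4. Zirconium-catalysed carboalumination (Me3Al, Cp2ZrCl2, CH2Cl2; then H2O) should convert the alkyne into (2S,4aS)-4a,7-dimethyl-2-(prop-1-en-2-yl)-2,3,4,4a,5,6,7,8-octahydronaphthalen-2-ol F5. Hydrogenation of the 1,1-disubstituted alkene only (H2, RhCl(PPh3)3, PhH) returns to 8.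

**Further compounds**
F1 | step 6 | (1R,2R,4aS,8aR)-8a-hydroxy-4a,7-dimethyl-2-(propan-2-yl)-2-(triethylsilyloxy)decahydronaphthalen-1-yl methanesulfonate | CC1C[C@]2(O)[C@@H](OS(C)(=O)=O)[C@](O[Si](CC)(CC)CC)(C(C)C)CC[C@]2(C)CC1
F2 | step 6 | (3R,3aR,8aS)-6,8a-dimethyl-3-(propan-2-yl)-3-(triethylsilyloxy)octahydroazulen-4(1H)-one | CC1CC(=O)[C@@H]2[C@](C)(CC[C@@]2(O[Si](CC)(CC)CC)C(C)C)CC1
F3 | step 4 | (1S,2R,4aS,8aR)-2,8a-dihydroxy-4a,7-dimethyl-2-(propan-2-yl)decahydronaphthalen-1-yl acetate | CC1C[C@]2(O)[C@@H](OC(C)=O)[C@](O)(C(C)C)CC[C@]2(C)CC1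
F4 | step 3 | (2S,4aS)-2-ethynyl-4a,7-dimethyl-2,3,4,4a,5,6,7,8-octahydronaphthalen-2-ol | CC1CC2=C[C@](O)(C#C)CC[C@]2(C)CC1
F5 | step 3 | (2S,4aS)-4a,7-dimethyl-2-(prop-1-en-2-yl)-2,3,4,4a,5,6,7,8-octahydronaphthalen-2-ol | CC1CC2=C[C@](O)(C(C)=C)CC[C@]2(C)CC1
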